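## The problem

Hierochin B (17) is a 2-aryl-2,3-dihydrobenzofuran. The tetrasubstituted benzene ring A is fused through C3a and C7a to the dihydrofuran ring B, and the 3,4-dimethoxyphenyl ring C sits on C2 (benzofuran numbering, O1 being the ring oxygen). Ring B holds the only two stereocentres, C2 (S, benzylic to ring C and bound to O1) and C3 (R, benzylic to ring A and bearing CH2OH), in a trans relation. Trans is favoured both kinetically and thermodynamically whenever the O1–C2 bond closes onto a planar benzylic carbon, so C3 can control C2 but not the reverse. The absolute problem is therefore the single tertiary centre C3, which must be made in a form that cannot enolise afterwards. The fragile parts are the (E)-cinnamyl alcohol on C5 (attacked by quinone oxidants and by acid) and the benzylic aryl ether C2–O1 (reopened by acid, dehydrogenated to the benzofuran by excess oxidant). One phenolic oxygen (O1) stands beside three methyl ethers, which rules out any late demethylation. The feature that allows a direct ring closure is that C2 is a CH2 group next to ring C, whose para-methoxy group makes it the most hydridic C–H position of an open precursor, and that it lies five atoms (O–C7a–C3a–C3–C2) from the ring A phenol oxygen that becomes O1.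

## Retrosynthesis

**Side chain.** The C5–vinyl bond is cut first, after the allylic alcohol is taken back to an acrylate ester. Target 17 comes from ester 16 by hydride reduction, and 16 from aryl bromide 14 and methyl acrylate (15) by a Heck reaction. The side chain has to come last because a cinnamyl alcohol would be oxidised by the quinone used for ring closure. The bromine that holds its place is inert to enolates, hydrides, fluoride and the quinone, and as a weak acceptor para to the phenol it lowers the donor strength of ring A where that matters. A formyl group would be a stronger acceptor but would need protection through the enolate and hydride steps. The forward steps must couple E-selectively at an electron-rich aryl bromide and reduce in a 1,2 sense without harm to the benzylic ether.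

**Ring B (key cut).** In 14 the O1–C2 bond is cut, giving the open phenol 13 with a CH2 group at C2. Cutting C2–C3 or C3–C3a would require both stereocentres to be made in the ring-forming event, and cutting O1–C7a would need a second halogen on ring A. The O1–C2 cut removes ring B and the C2 stereocentre together and leaves one stereocentre in an acyclic 2,3-diarylpropanol. The forward reaction must take hydride from C2–H in preference to C3–H and the phenol, close the five-membered ring, and place ring C trans to the hydroxymethyl arm. The primary alcohol stays free, because its only mode of attack on C2 would form an oxetane.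

**Phenol and alcohol.** Phenol 13 is traced to silyl ether 12 (O–Si cut) and 12 to the N-acyl oxazolidinone 11 (the CH2OH carbon returns to an imide carbonyl). The phenol must be masked as long as a carbonyl group sits next to the future C3, since a free phenoxide would attack that carbonyl. A silyl ether is chosen because fluoride removes it without acid or strong base. A shorter-looking plan was set aside: letting the phenol mask itself as a five-membered aryl lactone and creating C3 by asymmetric hydrogenation of its benzylidene derivative. The stereocentre would then be benzylic and α to an aryl ester at once, and could not be expected to survive base or hydride.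

**Stereocentre C3.** In 11 the bond between the stereocentre and the veratryl CH2 (the future C2–C3 bond) is cut, giving the imide 9 and 4-(bromomethyl)-1,2-dimethoxybenzene (10). This cut suits the Evans alkylation: arylacetyl imides form chelated Z-enolates, benzylic bromides are excellent electrophiles, and the sense of induction is predictable. Cutting the aryl–C3 bond would demand an asymmetric α-arylation, and cutting C3–CH2OH an asymmetric hydroxymethylation. With the (R)-auxiliary 7 the electrophile enters anti to the benzyl group and C3 results R.

**Ring A arm.** Imide 9 divides at the N–acyl bond into auxiliary 7 and acid 6, the silyl ether of hydroxy acid 4. The aryl–CH2 bond of 4 is cut ortho to the phenol: glyoxylic acid (2) adds to the phenoxide of 4-bromo-2-methoxyphenol (1), whose para position is blocked, to give mandelic acid 3, and removal of the benzylic hydroxyl gives 4. Bromine, methyl ether and phenol oxygen of ring A are thus bought in one compound. The forward steps must be ortho-selective and must reduce without loss of bromine.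

## Roads not taken

**Alternative 1:** Quinone methide [4+1] annulation with a chiral sulfonium ylide.
- Cut: C2–C3 and O1–C2. Ring A would arrive as the sulfone A2, 4-bromo-2-[2-(tert-butyldimethylsilyloxy)-1-(4-methylphenylsulfonyl)ethyl]-6-methoxyphenol, and ring C as the ylide of a veratryl sulfonium salt built on a chiral sulfide.
- Forward step: a carbonate base expels sulfinate from A2, the ylide carbon adds to the methide carbon (future C3), and the phenoxide displaces the sulfide at C2. This should give the silyl ether A1, (2S,3R)-5-bromo-3-(tert-butyldimethylsilyloxymethyl)-2-(3,4-dimethoxyphenyl)-7-methoxy-2,3-dihydrobenzofuran.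
- Merits: ring B and both stereocentres form in one convergent operation, trans is built into the anti-periplanar displacement, and the reaction class is well established. From A1 the end game would be that of the chosen plan plus a desilylation, so the route would be about three steps shorter.
- Weak points: the methide carbon carries a silyloxymethyl group instead of the aryl group of most precedents, and alkyl-substituted ortho-quinone methides tautomerise readily to 2-vinylphenols. The absolute configuration of both centres would rest on a stoichiometric chiral sulfide acting through a semi-stabilised benzylic ylide, where reversible addition makes the level of induction hard to foresee.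
- Comparison: this road is better in convergence and step count, and that is conceded. The chosen plan sets against it an auxiliary alkylation of predictable sense whose diastereomers can be separated, with C2 following by substrate control.

**Alternative 2:** Domino Heck–Suzuki diarylation of an aryloxyacrylate.
- Cut: C3–C3a and C2–aryl. The substrates would be the iodoaryl enol ether A4, methyl (E)-3-(4-formyl-2-iodo-6-methoxyphenoxy)prop-2-enoate, and the boronic acid A5, 3,4-dimethoxyphenylboronic acid.
- Forward step: with a palladium catalyst carrying a chiral bisphosphine and a phosphate base, oxidative addition at the C–I bond of A4 is followed by carbopalladation of the enol ether double bond, which closes ring B. The C2–palladium bond is then captured by A5, and the base equilibrates C3 to trans, giving A3, methyl (2S,3S)-2-(3,4-dimethoxyphenyl)-5-formyl-7-methoxy-2,3-dihydrobenzofuran-3-carboxylate.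
- Merits: the whole skeleton in two steps from simple materials, catalytic asymmetry, and a C5 aldehyde ready for olefination. One hydride reduction would then deliver both primary alcohols; on paper this is the shortest route (about five steps).
- Weak points: ring closure requires the arylpalladium to add in a 5-endo sense to the β-aryloxyacrylate. The known fate of this substrate class under palladium is the aromatic benzofuran-3-carboxylate by β-hydride elimination, which erases both stereocentres. Direct biaryl coupling of A4 with A5 competes, and induction at C2 by a bisphosphine in such a step has no close model.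
- Comparison: this road is better in brevity and in using catalytic rather than auxiliary-based asymmetry. The chosen plan sets against it that every step, the key step included, has a close model, and that the key step needs only diastereocontrol from an existing centre.

**Alternative 3:** Catellani annulation of an iodoanisole with a cis-glycidate.
- Cut: C3–C3a and O1–C7a. The substrates would be the aryl iodide A7, methyl 4-iodo-3-methoxybenzoate, and the cis-glycidate A8, methyl (2R,3R)-3-(3,4-dimethoxyphenyl)oxirane-2-carboxylate.
- Forward step: under the palladium/strained-alkene relay of the Catellani reaction, with a triarylphosphine and a carbonate base, the palladacycle from A7 is alkylated at its free ortho position by the ester-bearing epoxide carbon of A8 with inversion. After extrusion of the alkene the benzylic alkoxide closes ring B at the ipso carbon, giving A6, dimethyl (2S,3S)-2-(3,4-dimethoxyphenyl)-7-methoxy-2,3-dihydrobenzofuran-3,5-dicarboxylate.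
- Merits: convergent and redox-neutral, with an ortho C–H bond used in place of a prefunctionalised position. Both stereocentres are carried in with the epoxide, and inversion at one carbon of a cis-epoxide gives trans directly.
- Weak points: the annulation is established for terminal or lightly substituted epoxides opened at the less hindered carbon. Here the palladacycle must attack a secondary carbon α to an ester in preference to the benzylic carbon, while the electron-rich benzylic C–O bond of A8 is prone to ionisation and rearrangement, which would cost stereochemical integrity. Enantioenriched cis-glycidates are harder to obtain than trans ones. A6 carries two esters, so the C5 ester needs reduction, selective benzylic oxidation, olefination and reduction (about four steps after the key step, against two here).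
- Comparison: this road is equal or better in convergence, and its source of chirality is in principle as secure as an auxiliary. The chosen plan answers with a ring closure whose regiochemistry is fixed by the tether, and with the shorter end game.

Key step: step 8

Assumption: 4-(bromomethyl)-1,2-dimethoxybenzene (10) and both antipodes of 4-benzyl-2-oxazolidinone are treated as catalogue chemicals; 10 is used freshly because benzylic bromides of this kind ionise on storage.

## Route

Step 1
Reactants: 1 4-bromo-2-methoxyphenol; 2 glyoxylic acid
Product: 3 2-(5-bromo-2-hydroxy-3-methoxyphenyl)-2-hydroxyacetic acid (racemic)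
Conditions: NaOH (aq.), H2O, 45 °C; then HCl (aq.)
Reagents that add atoms: none
Why: Ortho-hydroxyalkylation of a phenoxide by glyoxylate (mandelic acid condensation); the para position is blocked by bromine, so the only activated carbon is the one ortho to the phenoxide. The new carbinol centre is racemic and is removed in step 2.

Step 2
Reactants: 3 2-(5-bromo-2-hydroxy-3-methoxyphenyl)-2-hydroxyacetic acid
Product: 4 2-(5-bromo-2-hydroxy-3-methoxyphenyl)acetic acid
Conditions: SnCl2·2H2O, conc. HCl, AcOH, 80 °C; then NaOH (aq.), rt; then HCl (aq.), 0 °C
Reagents that add atoms: none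
Why: Acid ionises the ortho-hydroxybenzylic alcohol and SnCl2 reduces the cation (divalent tin to tetravalent tin), the classical deoxygenation of hydroxymandelic acids to arylacetic acids. Aryl bromide and methyl ether are inert, and the brief basic treatment in the work-up ensures that the material is collected as the open hydroxy acid.

Step 3
Reactants: 4 2-(5-bromo-2-hydroxy-3-methoxyphenyl)acetic acid
Product: 6 2-[5-bromo-2-(tert-butyldimethylsilyloxy)-3-methoxyphenyl]acetic acid, via the doubly silylated silyl ester 5 (not isolated)
Conditions: TBSCl (2.5 equiv), imidazole, DMF, rt; then AcOH/THF/H2O, rt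
Reagents that add atoms: tert-butyldimethylsilyl chloride, CC(C)(C)[Si](C)(C)Cl
Why: Silylation of phenol and acid followed by selective solvolysis of the far more labile silyl ester. The hindered aryl silyl ether is stable to dilute acetic acid.

Step 4
Reactants: 6 2-[5-bromo-2-(tert-butyldimethylsilyloxy)-3-methoxyphenyl]acetic acid; 7 (R)-4-benzyl-2-oxazolidinone
Product: 9 (R)-4-benzyl-3-{2-[5-bromo-2-(tert-butyldimethylsilyloxy)-3-methoxyphenyl]acetyl}oxazolidin-2-one, via the mixed pivalic anhydride 8 (not isolated)
Conditions: t-BuCOCl, Et3N, THF, −20 °C; then 7, LiCl, −20 °C to rt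
Reagents that add atoms: none
Why: N-Acylation of the oxazolidinone through a mixed pivalic anhydride, with LiCl and Et3N activating the auxiliary so that no strong base meets the arylacetyl unit. Attack occurs at the less hindered arylacetyl carbonyl.

Step 5
Reactants: 9 (R)-4-benzyl-3-{2-[5-bromo-2-(tert-butyldimethylsilyloxy)-3-methoxyphenyl]acetyl}oxazolidin-2-one; 10 4-(bromomethyl)-1,2-dimethoxybenzene
Product: 11 (R)-4-benzyl-3-{(R)-2-[5-bromo-2-(tert-butyldimethylsilyloxy)-3-methoxyphenyl]-3-(3,4-dimethoxyphenyl)propanoyl}oxazolidin-2-one
Conditions: NaN(SiMe3)2 (1.05 equiv), THF, −78 °C; then 10, −78 to −40 °C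
Reagents that add atoms: none
Why: Evans asymmetric alkylation: the chelated sodium (Z)-enolate is attacked by the benzylic bromide on the face opposite the benzyl group of the (R)-auxiliary, which sets the future C3 as R. Low temperature and near-stoichiometric base keep the acidic α-aryl centre from epimerising.

Step 6
Reactants: 11 (R)-4-benzyl-3-{(R)-2-[5-bromo-2-(tert-butyldimethylsilyloxy)-3-methoxyphenyl]-3-(3,4-dimethoxyphenyl)propanoyl}oxazolidin-2-one
Product: 12 (R)-2-[5-bromo-2-(tert-butyldimethylsilyloxy)-3-methoxyphenyl]-3-(3,4-dimethoxyphenyl)propan-1-ol
Conditions: LiBH4, H2O (1 equiv), Et2O, 0 °C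
Reagents that add atoms: none
Why: Reductive removal of the auxiliary: the exocyclic imide carbonyl is reduced faster than the ring carbamate, and at 0 °C the stereocentre should not enolise before it is taken out of conjugation. Aryl bromide and silyl ether are inert, and the auxiliary is recovered.

Step 7
Reactants: 12 (R)-2-[5-bromo-2-(tert-butyldimethylsilyloxy)-3-methoxyphenyl]-3-(3,4-dimethoxyphenyl)propan-1-ol
Product: 13 (R)-4-bromo-2-[1-(3,4-dimethoxyphenyl)-3-hydroxypropan-2-yl]-6-methoxyphenol
Conditions: Bu4NF, AcOH, THF, 0 °C
Reagents that add atoms: none
Why: Fluoride cleavage of the aryl silyl ether, buffered by acetic acid. Nothing else is fluoride-sensitive, and the stereocentre, no longer next to a carbonyl group, cannot epimerise.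

Step 8
Reactants: 13 (R)-4-bromo-2-[1-(3,4-dimethoxyphenyl)-3-hydroxypropan-2-yl]-6-methoxyphenol
Product: 14 [(2S,3R)-5-bromo-2-(3,4-dimethoxyphenyl)-7-methoxy-2,3-dihydrobenzofuran-3-yl]methanol
Conditions: DDQ (1.05 equiv), 4 Å molecular sieves, CH2Cl2, 0 °C to rt
Reagents that add atoms: none
Why: DDQ forms a charge-transfer complex with the dimethoxyarene ring C and removes hydride from the adjacent CH2, giving a para-methoxy-stabilised benzylic cation paired with the hydroquinone anion. The ring A phenol oxygen, five atoms away, adds to this cation in a 5-exo-trig closure (the cationic carbon is the exocyclic end of the quinoid C2=C1′ bond) and the hydroquinone anion takes the phenolic proton. The closest known reaction type is the DDQ oxidative cyclisation of 2-(2-arylethyl)phenols and 1-(2-hydroxyaryl)-3-arylpropanes bearing alkoxyaryl groups to 2-aryl-dihydrobenzofurans and flavans, together with DDQ benzylic etherification in the lignan series. The new C2 stereocentre is controlled by C3: in the envelope-like transition state the planar cation turns its aryl group away from the hydroxymethyl arm, and because the benzylic C2–O1 bond can reopen under the weakly acidic hydroquinone, any cis isomer should drain to the more stable trans (2S,3R) product. The step needs site selectivity for C2–H over C3–H. Ring C, with two methoxy donors (one para to the CH2), is the better donor, whereas ring A is damped by bromine para to the hydroxyl, and a cation at C3 would carry a β-oxygen and require a crowded fully substituted methide geometry. The primary alcohol does not compete, since it could only form an oxetane. One equivalent of oxidant at low temperature and the exclusion of water restrain a second hydride loss from the product C2–H (aromatisation to the benzofuran) and hydroxylation of the cation; no cinnamyl alcohol is present at this stage.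

Step 9
Reactants: 14 [(2S,3R)-5-bromo-2-(3,4-dimethoxyphenyl)-7-methoxy-2,3-dihydrobenzofuran-3-yl]methanol; 15 methyl acrylate
Product: 16 methyl (E)-3-[(2S,3R)-2-(3,4-dimethoxyphenyl)-3-(hydroxymethyl)-7-methoxy-2,3-dihydrobenzofuran-5-yl]prop-2-enoate
Conditions: Pd(OAc)2 (5 mol%), P(o-tol)3 (10 mol%), Et3N, DMF, 100 °C
Reagents that add atoms: none
Why: Heck reaction: oxidative addition of the unhindered aryl bromide to zerovalent palladium, syn insertion of the acrylate and syn β-hydride elimination give the (E)-cinnamate. The free alcohol and both stereocentres are spectators under amine base.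

Step 10
Reactants: 16 methyl (E)-3-[(2S,3R)-2-(3,4-dimethoxyphenyl)-3-(hydroxymethyl)-7-methoxy-2,3-dihydrobenzofuran-5-yl]prop-2-enoate
Product: 17 (E)-3-[(2S,3R)-2-(3,4-dimethoxyphenyl)-3-(hydroxymethyl)-7-methoxy-2,3-dihydrobenzofuran-5-yl]prop-2-en-1-ol (Hierochin B)
Conditions: i-Bu2AlH (4 equiv), CH2Cl2, −78 to 0 °C; aq. potassium sodium tartrate
Reagents that add atoms: none
Why: 1,2-Reduction of the conjugated ester to the allylic alcohol by i-Bu2AlH, the excess covering the free hydroxyl. Low temperature avoids conjugate reduction and Lewis-acid opening of the benzylic ether, and the tartrate work-up avoids acid.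

## Compound list

1 | 4-bromo-2-methoxyphenol | COc1cc(Br)ccc1O | starting material
2 | glyoxylic acid | O=CC(=O)O | starting material
3 | 2-(5-bromo-2-hydroxy-3-methoxyphenyl)-2-hydroxyacetic acid (racemic) | COc1cc(Br)cc(C(O)C(=O)O)c1O | intermediate
4 | 2-(5-bromo-2-hydroxy-3-methoxyphenyl)acetic acid | COc1cc(Br)cc(CC(=O)O)c1O | intermediate
5 | tert-butyldimethylsilyl 2-[5-bromo-2-(tert-butyldimethylsilyloxy)-3-methoxyphenyl]acetate | COc1cc(Br)cc(CC(=O)O[Si](C)(C)C(C)(C)C)c1O[Si](C)(C)C(C)(C)C | intermediate
6 | 2-[5-bromo-2-(tert-butyldimethylsilyloxy)-3-methoxyphenyl]acetic acid | COc1cc(Br)cc(CC(=O)O)c1O[Si](C)(C)C(C)(C)C | intermediate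
7 | (R)-4-benzyl-2-oxazolidinone | O=C1N[C@H](Cc2ccccc2)CO1 | starting material
8 | 2-[5-bromo-2-(tert-butyldimethylsilyloxy)-3-methoxyphenyl]acetic pivalic anhydride | COc1cc(Br)cc(CC(=O)OC(=O)C(C)(C)C)c1O[Si](C)(C)C(C)(C)C | intermediate
9 | (R)-4-benzyl-3-{2-[5-bromo-2-(tert-butyldimethylsilyloxy)-3-methoxyphenyl]acetyl}oxazolidin-2-one | COc1cc(Br)cc(CC(=O)N2[C@H](Cc3ccccc3)COC2=O)c1O[Si](C)(C)C(C)(C)C | intermediate
10 | 4-(bromomethyl)-1,2-dimethoxybenzene | COc1ccc(CBr)cc1OC | starting material
11 | (R)-4-benzyl-3-{(R)-2-[5-bromo-2-(tert-butyldimethylsilyloxy)-3-methoxyphenyl]-3-(3,4-dimethoxyphenyl)propanoyl}oxazolidin-2-one | COc1ccc(C[C@@H](C(=O)N2[C@H](Cc3ccccc3)COC2=O)c2cc(Br)cc(OC)c2O[Si](C)(C)C(C)(C)C)cc1OC | intermediate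
12 | (R)-2-[5-bromo-2-(tert-butyldimethylsilyloxy)-3-methoxyphenyl]-3-(3,4-dimethoxyphenyl)propan-1-ol | COc1ccc(C[C@@H](CO)c2cc(Br)cc(OC)c2O[Si](C)(C)C(C)(C)C)cc1OC | intermediate
13 | (R)-4-bromo-2-[1-(3,4-dimethoxyphenyl)-3-hydroxypropan-2-yl]-6-methoxyphenol | COc1ccc(C[C@@H](CO)c2cc(Br)cc(OC)c2O)cc1OC | intermediate
14 | [(2S,3R)-5-bromo-2-(3,4-dimethoxyphenyl)-7-methoxy-2,3-dihydrobenzofuran-3-yl]methanol | COc1ccc([C@H]2Oc3c(OC)cc(Br)cc3[C@@H]2CO)cc1OC | intermediate
15 | methyl acrylate | C=CC(=O)OC | starting material
16 | methyl (E)-3-[(2S,3R)-2-(3,4-dimethoxyphenyl)-3-(hydroxymethyl)-7-methoxy-2,3-dihydrobenzofuran-5-yl]prop-2-enoate | COc1ccc([C@H]2Oc3c(OC)cc(/C=C/C(=O)OC)cc3[C@@H]2CO)cc1OC | intermediate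
17 | Hierochin B, (E)-3-[(2S,3R)-2-(3,4-dimethoxyphenyl)-3-(hydroxymethyl)-7-methoxy-2,3-dihydrobenzofuran-5-yl]prop-2-en-1-ol | COc1ccc([C@H]2Oc3c(OC)cc(/C=C/CO)cc3[C@@H]2CO)cc1OC | target

## Step count and least certain steps

Total step count: 10. Longest linear sequence: 10 steps (1 to 17); compounds 2, 7, 10 and 15 enter as purchased reagents.

**Step 8 (key step).**
- Risk: oxidation at the wrong site. Hydride loss from C3–H assisted by the free phenol would erase the C3 stereocentre through an ortho-quinone-methide pathway, and a second hydride loss from the product at C2–H would lead to aromatisation. Fragmentation of the cation with loss of formaldehyde is a lesser possibility. The cause is that ring A, though damped by bromine, is still a phenol, and that the product C2–H is benzylic and α to oxygen.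
- Fallback: bring C2 in already oxygenated and close the same O1–C2 bond by ionisation instead of C–H oxidation. It sets out from acid 6. Acylation of (S)-4-benzyl-2-oxazolidinone as in step 4 gives (S)-4-benzyl-3-{2-[5-bromo-2-(tert-butyldimethylsilyloxy)-3-methoxyphenyl]acetyl}oxazolidin-2-one F1. Evans syn-aldol addition (n-Bu2BOTf, i-Pr2NEt, CH2Cl2, −78 to 0 °C) to 3,4-dimethoxybenzaldehyde gives (S)-4-benzyl-3-{(2S,3S)-2-[5-bromo-2-(tert-butyldimethylsilyloxy)-3-methoxyphenyl]-3-(3,4-dimethoxyphenyl)-3-hydroxypropanoyl}oxazolidin-2-one F2. The boron enolate reacts on the face opposite to that used by the chelated sodium enolate, so the antipodal auxiliary delivers the same C3 configuration. LiBH4 then gives (1S,2R)-2-[5-bromo-2-(tert-butyldimethylsilyloxy)-3-methoxyphenyl]-1-(3,4-dimethoxyphenyl)propane-1,3-diol F3, and Bu4NF/AcOH gives (1S,2R)-2-(5-bromo-2-hydroxy-3-methoxyphenyl)-1-(3,4-dimethoxyphenyl)propane-1,3-diol F4. Catalytic TsOH in CH2Cl2 ionises the benzylic alcohol to the same veratryl cation, which the phenol captures under thermodynamic control to give 14, where the route is rejoined. The carbinol configuration is lost in the cation and does not matter.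

**Step 1.**
- Risk: slow substitution at the only activated position of a ring deactivated by bromine, so that disproportionation of glyoxylate in base and condensation of the product with a second phenol gain ground.
- Fallback: introduce the two-carbon arm by sigmatropic rearrangement. It sets out from 1. Allyl bromide and K2CO3 in acetone give 4-bromo-2-methoxy-1-(prop-2-en-1-yloxy)benzene F5. Claisen rearrangement at about 200 °C gives 4-bromo-2-methoxy-6-(prop-2-en-1-yl)phenol F6, only one ortho position being free. TBSCl and imidazole give tert-butyl[4-bromo-2-methoxy-6-(prop-2-en-1-yl)phenoxy]dimethylsilane F7. Lemieux–Johnson cleavage (OsO4 cat., NaIO4, 2,6-lutidine, dioxane/H2O) gives 2-[5-bromo-2-(tert-butyldimethylsilyloxy)-3-methoxyphenyl]acetaldehyde F8, and Pinnick oxidation (NaClO2, NaH2PO4, 2-methyl-2-butene) converts it to acid 6, where the route is rejoined.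

**Step 5.**
- Risk: loss of stereochemical purity by epimerisation of the acidic α-aryl centre under excess base, or decay of the aryl-stabilised enolate by expulsion of the auxiliary or by silyl transfer from the neighbouring aryl ether.
- Fallback: set C3 by catalytic asymmetric hydrogenation instead of enolate alkylation. It sets out from acid 6. Perkin condensation with 3,4-dimethoxybenzaldehyde (Ac2O, Et3N, 100 °C) gives (E)-2-[5-bromo-2-(tert-butyldimethylsilyloxy)-3-methoxyphenyl]-3-(3,4-dimethoxyphenyl)prop-2-enoic acid F9. Hydrogenation with a chiral spiro phosphine–oxazoline iridium catalyst of the type [Ir(cod)(SIPHOX)]BArF (or with Ru(OAc)2(BINAP)), the ligand antipode being chosen for the R acid, gives (R)-2-[5-bromo-2-(tert-butyldimethylsilyloxy)-3-methoxyphenyl]-3-(3,4-dimethoxyphenyl)propanoic acid F10. BH3·THF reduces this acid to alcohol 12, where the route is rejoined.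

**Step 6.**
- Risk: hydride attack at the ring carbonyl of the hindered imide (opening of the auxiliary in place of its release), or enolisation of the α-aryl imide by the basic borohydride before reduction.
- Fallback: exchange the leaving group before reducing. It sets out from imide 11. LiSEt (from EtSH and n-BuLi, THF, 0 °C), weakly basic and selective for the exocyclic carbonyl, gives S-ethyl (R)-2-[5-bromo-2-(tert-butyldimethylsilyloxy)-3-methoxyphenyl]-3-(3,4-dimethoxyphenyl)propanethioate F11. LiBH4 in THF reduces the unhindered thioester to alcohol 12, where the route is rejoined.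

## Further compounds

F1 | step 8 | (S)-4-benzyl-3-{2-[5-bromo-2-(tert-butyldimethylsilyloxy)-3-methoxyphenyl]acetyl}oxazolidin-2-one | COc1cc(Br)cc(CC(=O)N2[C@@H](Cc3ccccc3)COC2=O)c1O[Si](C)(C)C(C)(C)C
F2 | step 8 | (S)-4-benzyl-3-{(2S,3S)-2-[5-bromo-2-(tert-butyldimethylsilyloxy)-3-methoxyphenyl]-3-(3,4-dimethoxyphenyl)-3-hydroxypropanoyl}oxazolidin-2-one | COc1ccc([C@@H](O)[C@@H](C(=O)N2[C@@H](Cc3ccccc3)COC2=O)c2cc(Br)cc(OC)c2O[Si](C)(C)C(C)(C)C)cc1OC
F3 | step 8 | (1S,2R)-2-[5-bromo-2-(tert-butyldimethylsilyloxy)-3-methoxyphenyl]-1-(3,4-dimethoxyphenyl)propane-1,3-diol | COc1ccc([C@@H](O)[C@@H](CO)c2cc(Br)cc(OC)c2O[Si](C)(C)C(C)(C)C)cc1OC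
F4 | step 8 | (1S,2R)-2-(5-bromo-2-hydroxy-3-methoxyphenyl)-1-(3,4-dimethoxyphenyl)propane-1,3-diol | COc1ccc([C@@H](O)[C@@H](CO)c2cc(Br)cc(OC)c2O)cc1OC
F5 | step 1 | 4-bromo-2-methoxy-1-(prop-2-en-1-yloxy)benzene | C=CCOc1ccc(Br)cc1OC
F6 | step 1 | 4-bromo-2-methoxy-6-(prop-2-en-1-yl)phenol | C=CCc1cc(Br)cc(OC)c1O
F7 | step 1 | tert-butyl[4-bromo-2-methoxy-6-(prop-2-en-1-yl)phenoxy]dimethylsilane | C=CCc1cc(Br)cc(OC)c1O[Si](C)(C)C(C)(C)C
F8 | step 1 | 2-[5-bromo-2-(tert-butyldimethylsilyloxy)-3-methoxyphenyl]acetaldehyde | COc1cc(Br)cc(CC=O)c1O[Si](C)(C)C(C)(C)C
F9 | step 5 | (E)-2-[5-bromo-2-(tert-butyldimethylsilyloxy)-3-methoxyphenyl]-3-(3,4-dimethoxyphenyl)prop-2-enoic acid | COc1ccc(/C=C(/C(=O)O)c2cc(Br)cc(OC)c2O[Si](C)(C)C(C)(C)C)cc1OC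
F10 | step 5 | (R)-2-[5-bromo-2-(tert-butyldimethylsilyloxy)-3-methoxyphenyl]-3-(3,4-dimethoxyphenyl)propanoic acid | COc1ccc(C[C@@H](C(=O)O)c2cc(Br)cc(OC)c2O[Si](C)(C)C(C)(C)C)cc1OC
F11 | step 6 | S-ethyl (R)-2-[5-bromo-2-(tert-butyldimethylsilyloxy)-3-methoxyphenyl]-3-(3,4-dimethoxyphenyl)propanethioate | COc1ccc(C[C@@H](C(=O)SCC)c2cc(Br)cc(OC)c2O[Si](C)(C)C(C)(C)C)cc1OC
A1 | alternative 1 | (2S,3R)-5-bromo-3-(tert-butyldimethylsilyloxymethyl)-2-(3,4-dimethoxyphenyl)-7-methoxy-2,3-dihydrobenzofuran | COc1ccc([C@H]2Oc3c(OC)cc(Br)cc3[C@@H]2CO[Si](C)(C)C(C)(C)C)cc1OC
A2 | alternative 1 | 4-bromo-2-[2-(tert-butyldimethylsilyloxy)-1-(4-methylphenylsulfonyl)ethyl]-6-methoxyphenol (racemic) | COc1cc(Br)cc(C(CO[Si](C)(C)C(C)(C)C)S(=O)(=O)c2ccc(C)cc2)c1O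
A3 | alternative 2 | methyl (2S,3S)-2-(3,4-dimethoxyphenyl)-5-formyl-7-methoxy-2,3-dihydrobenzofuran-3-carboxylate | COc1ccc([C@H]2Oc3c(OC)cc(C=O)cc3[C@@H]2C(=O)OC)cc1OC
A4 | alternative 2 | methyl (E)-3-(4-formyl-2-iodo-6-methoxyphenoxy)prop-2-enoate | COC(=O)/C=C/Oc1c(I)cc(C=O)cc1OC
A5 | alternative 2 | 3,4-dimethoxyphenylboronic acid | COc1ccc(B(O)O)cc1OC
A6 | alternative 3 | dimethyl (2S,3S)-2-(3,4-dimethoxyphenyl)-7-methoxy-2,3-dihydrobenzofuran-3,5-dicarboxylate | COc1ccc([C@H]2Oc3c(OC)cc(C(=O)OC)cc3[C@@H]2C(=O)OC)cc1OC
A7 | alternative 3 | methyl 4-iodo-3-methoxybenzoate | COC(=O)c1ccc(I)c(OC)c1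
A8 | alternative 3 | methyl (2R,3R)-3-(3,4-dimethoxyphenyl)oxirane-2-carboxylate (cis) | COc1ccc([C@H]2O[C@H]2C(=O)OC)cc1OC
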